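**Plan**
Retrosynthetic cuts, in order: the three phenols back to MOM ethers and C4=O back to a C4 carbinol; then O1–C8a (ring C); then C3–C4 (aldol); and in ring B the benzylic homologation carbon (future C2) and the C5'–prenyl bond.
Enabling feature: in ring A, O5 and O7 are both meta to C8a and O7 sits next to C8. A C8≡C8a aryne, made from a C8 bromide, is therefore polarised for attack at C8a, where the C4a side chain holds O1 for a six-membered closure. The third phloroglucinol oxygen enters a cheap resorcinol aldehyde by cine-substitution.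
Forward order: rings A and B are bought. The ring B acid is made into its imide, which undergoes a syn aldol with the ring A aldehyde. Reductive auxiliary removal gives the 1,3-diol, the aryne closure forms ring C, and C4 oxidation and MOM removal finish the route.
Stereochemistry: C3 is set by (R)-4-benzyloxazolidinone in the boron aldol and stays non-enolisable (C4 as carbinol) through every basic step. The helpers leave again: the auxiliary in step 9, the bromine in step 10, the C4 centre in step 11.

Key step: step 10

Assumption: 1, 8, 11 and the named reagents are taken as commercial. At C3 the priority order is C4 > C2 > C1' > H, so the drawn centre is S. ArB stands for 4-methoxy-3-(methoxymethoxy)-5-(3-methylbut-2-en-1-yl)phenyl.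

Step 1
Reactants: 1 3-bromo-4,5-dihydroxybenzaldehyde
Product: 2 3-bromo-5-hydroxy-4-methoxybenzaldehyde
Conditions: MeI, Li2CO3, DMF, 45 °C
Reagents that add atoms: methyl iodide, CI
Why: Regioselective Williamson O-methylation, because the 4-OH (para to the formyl group, ortho to bromine) is the more acidic phenol and one equivalent of weak base should ionise and alkylate it alone.

Step 2
Reactants: 2 3-bromo-5-hydroxy-4-methoxybenzaldehyde
Product: 3 3-bromo-4-methoxy-5-(methoxymethoxy)benzaldehyde
Conditions: MOMCl, i-Pr2NEt, CH2Cl2, 0 °C → rt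
Reagents that add atoms: chloromethyl methyl ether, COCCl
Why: Standard MOM ether formation on the remaining phenol, chosen because this acetal must later survive a boron Lewis acid, a hydride and a lithium amide.

Step 3
Reactants: 3 3-bromo-4-methoxy-5-(methoxymethoxy)benzaldehyde
Product: 4 4-methoxy-3-(methoxymethoxy)-5-(3-methylbut-2-en-1-yl)benzaldehyde
Conditions: prenylboronic acid pinacol ester, Pd(dppf)Cl2 (cat.), K2CO3, DMF–H2O, 80 °C
Reagents that add atoms: 4,4,5,5-tetramethyl-2-(3-methylbut-2-en-1-yl)-1,3,2-dioxaborolane, CC(C)=CCB1OC(C)(C)C(C)(C)O1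
Why: Suzuki–Miyaura allyl–aryl coupling, in which the wide-bite-angle dppf ligand should direct reductive elimination to the unsubstituted allyl terminus and give the linear prenyl arene, with aldehyde and acetal inert.

Step 4
Reactants: 4 4-methoxy-3-(methoxymethoxy)-5-(3-methylbut-2-en-1-yl)benzaldehyde
Product: 6 2-ArB-acetonitrile, via vinyl formamide 5 (not isolated)
Conditions: TosMIC, t-BuOK, DME, −35 °C; then MeOH, reflux
Reagents that add atoms: tosylmethyl isocyanide, Cc1ccc(cc1)S(=O)(=O)C[N+]#[C-]
Why: Van Leusen reductive cyanation, in which the TosMIC anion adds to the aldehyde, the oxazoline opens to 5, and methanolysis of the formyl group with loss of sulfinate leaves the homologous nitrile whose new carbon becomes C2.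

Step 5
Reactants: 6 2-ArB-acetonitrile
Product: 7 2-ArB-acetic acid
Conditions: KOH, EtOH–H2O, reflux; then cold dilute HCl to pH 4
Reagents that add atoms: water, O; potassium hydroxide, [K+].[OH-]
Why: Alkaline nitrile hydrolysis, to which the aryl acetal, the methyl ether and the trisubstituted alkene are inert, followed by a brief cold acidification that spares the MOM group.

Step 6
Reactants: 7 2-ArB-acetic acid; 8 (4R)-4-benzyl-1,3-oxazolidin-2-one
Product: 10 (4R)-4-benzyl-3-(2-ArB-acetyl)-1,3-oxazolidin-2-one, via mixed anhydride 9 (not isolated)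
Conditions: PivCl, Et3N, THF, −20 °C; then 8, LiCl, rt
Reagents that add atoms: pivaloyl chloride, CC(C)(C)C(=O)Cl (its acyl group is held only by 9)
Why: N-acylation of the oxazolidinone through the mixed pivalic anhydride with LiCl activation, a mild protocol that keeps strong base away from the acidic arylacetyl unit.

Step 7
Reactants: 11 5-bromo-2,4-dihydroxybenzaldehyde
Product: 12 5-bromo-2,4-bis(methoxymethoxy)benzaldehyde
Conditions: NaH, DMF, 0 °C; MOMCl, 0 °C → rt
Reagents that add atoms: chloromethyl methyl ether, COCCl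
Why: Double MOM ether formation, with NaH used so that the hydrogen-bonded 2-OH is alkylated as well as the 4-OH.

Step 8
Reactants: 10 (4R)-4-benzyl-3-(2-ArB-acetyl)-1,3-oxazolidin-2-one; 12 5-bromo-2,4-bis(methoxymethoxy)benzaldehyde
Product: 15 (4R)-4-benzyl-3-{(2R,3R)-2-ArB-3-[5-bromo-2,4-bis(methoxymethoxy)phenyl]-3-hydroxypropanoyl}-1,3-oxazolidin-2-one, via boron enolate 13 (not isolated), via boron aldolate 14 (not isolated)
Conditions: Bu2BOTf, Et3N, CH2Cl2, −78 → 0 °C; 12, −78 → 0 °C; then pH 7 buffer, MeOH, H2O2, 0 °C
Reagents that add atoms: dibutylboron triflate, CCCCB(CCCC)OS(=O)(=O)C(F)(F)F (its Bu2B unit is held only by 13 and 14)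
Why: Evans syn aldol, in which soft enolisation gives the Z boron enolate 13 that adds through a Zimmerman–Traxler chair on the face remote from the auxiliary benzyl group, setting C3 (2R here, the future 3S) and the helper centre C4 on a mono-ortho-substituted, unhindered aldehyde.

Step 9
Reactants: 15 (4R)-4-benzyl-3-{(2R,3R)-2-ArB-3-[5-bromo-2,4-bis(methoxymethoxy)phenyl]-3-hydroxypropanoyl}-1,3-oxazolidin-2-one
Product: 16 (1R,2S)-2-ArB-1-[5-bromo-2,4-bis(methoxymethoxy)phenyl]propane-1,3-diol
Conditions: LiBH4, Et2O–THF, H2O (1 equiv), 0 °C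
Reagents that add atoms: none
Why: Reductive cleavage of the imide with LiBH4 turns the acyl carbon into the C2 hydroxymethyl group and returns the auxiliary without touching C3, the aryl bromide, the acetals or the alkene.

Step 10
Reactants: 16 (1R,2S)-2-ArB-1-[5-bromo-2,4-bis(methoxymethoxy)phenyl]propane-1,3-diol
Product: 18 (3S,4R)-3-ArB-5,7-bis(methoxymethoxy)-3,4-dihydro-2H-chromen-4-ol (trans), via aryne 17 (not isolated)
Conditions: 2,2,6,6-tetramethylpiperidine, n-BuLi, THF, 0 °C (gives LiTMP, excess); 16, −78 → −10 °C; H2O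
Reagents that add atoms: none
Why: LiTMP first turns both hydroxyls into lithium alkoxides and then removes H8a, the only hydrogen ortho to the C8 bromide and one that the neighbouring C4–OLi helps the base to reach, and loss of LiBr gives the C8≡C8a aryne 17. The primary alkoxide O1 adds to C8a in a 6-exo-dig closure of ring C, and the resulting C8 aryl anion, stabilised by the adjacent O7 acetal, is protonated by tetramethylpiperidine, so bromine leaves C8 while oxygen enters C8a (cine-substitution). The closest known reaction types are the base-induced aryne cyclisation of halogenoarenes bearing a tethered alcohol, which gives chromans, and the generation of 3,5-dialkoxyarynes from 4-halogenoresorcinol diethers with lithium amides. No stereocentre is formed, and C3 and C4 are spectators because at the carbinol oxidation level C3–H is merely benzylic and can be neither removed by the amide nor lost by beta-elimination. Regioselectivity is doubly secured, since the inductive pull of O7 makes C8a the electrophilic aryne terminus and the tether can reach only C8a, while the C4 alkoxide could close only a four-membered ring and stays idle. Capture of the aryne by amine is countered by the hindered base and the intramolecular trap, and the low temperature permitted by fast LiBr loss should spare the doubly activated prenyl CH2.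

Step 11
Reactants: 18 (3S,4R)-3-ArB-5,7-bis(methoxymethoxy)-3,4-dihydro-2H-chromen-4-ol
Product: 19 (3S)-3-ArB-5,7-bis(methoxymethoxy)-2,3-dihydro-4H-chromen-4-one
Conditions: Dess–Martin periodinane, NaHCO3, CH2Cl2, 0 °C → rt
Reagents that add atoms: none
Why: Dess–Martin oxidation under bicarbonate buffering, a fast neutral method known to convert isoflavan-4-ols and other alcohols next to epimerisable centres into ketones with the alpha carbon retained, which here erases the helper centre C4.

Step 12
Reactants: 19 (3S)-3-ArB-5,7-bis(methoxymethoxy)-2,3-dihydro-4H-chromen-4-one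
Product: 20 (3S)-5,7,3'-trihydroxy-4'-methoxy-5'-prenylisoflavanone
Conditions: HCl in MeOH (dilute), THF, 0 °C → rt, stopped at full conversion
Reagents that add atoms: none
Why: Acid-catalysed transacetalisation of the three aryl MOM ethers to methanol, where acetal cleavage should far outrun acid-catalysed enolisation of the aryl ketone, base is avoided altogether, and the prenyl group has no free ortho phenol to cyclise with, so C3 should stay S.

**Compound list**
1 | 3-bromo-4,5-dihydroxybenzaldehyde | O=Cc1cc(O)c(O)c(Br)c1 | starting material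
2 | 3-bromo-5-hydroxy-4-methoxybenzaldehyde | O=Cc1cc(O)c(OC)c(Br)c1 | intermediate
3 | 3-bromo-4-methoxy-5-(methoxymethoxy)benzaldehyde | O=Cc1cc(OCOC)c(OC)c(Br)c1 | intermediate
4 | 4-methoxy-3-(methoxymethoxy)-5-(3-methylbut-2-en-1-yl)benzaldehyde | O=Cc1cc(OCOC)c(OC)c(CC=C(C)C)c1 | intermediate
5 | N-[2-ArB-1-(4-methylphenylsulfonyl)ethenyl]formamide (not isolated) | O=CNC(=Cc1cc(OCOC)c(OC)c(CC=C(C)C)c1)S(=O)(=O)c2ccc(C)cc2 | intermediate
6 | 2-ArB-acetonitrile | N#CCc1cc(OCOC)c(OC)c(CC=C(C)C)c1 | intermediate
7 | 2-ArB-acetic acid | OC(=O)Cc1cc(OCOC)c(OC)c(CC=C(C)C)c1 | intermediate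
8 | (4R)-4-benzyl-1,3-oxazolidin-2-one | O=C1N[C@H](Cc2ccccc2)CO1 | starting material
9 | mixed anhydride of 7 and pivalic acid (not isolated) | CC(C)(C)C(=O)OC(=O)Cc1cc(OCOC)c(OC)c(CC=C(C)C)c1 | intermediate
10 | (4R)-4-benzyl-3-(2-ArB-acetyl)-1,3-oxazolidin-2-one | O=C(Cc1cc(OCOC)c(OC)c(CC=C(C)C)c1)N2[C@H](Cc3ccccc3)COC2=O | intermediate
11 | 5-bromo-2,4-dihydroxybenzaldehyde | O=Cc1cc(Br)c(O)cc1O | starting material
12 | 5-bromo-2,4-bis(methoxymethoxy)benzaldehyde | O=Cc1cc(Br)c(OCOC)cc1OCOC | intermediate
13 | (Z)-dibutylboron enolate of 10 (not isolated) | CCCCB(CCCC)O/C(=C\c1cc(OCOC)c(OC)c(CC=C(C)C)c1)N2[C@H](Cc3ccccc3)COC2=O | intermediate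
14 | O-dibutylboron aldolate of 15 (not isolated) | COCOc1cc([C@@H](C(=O)N2[C@H](Cc3ccccc3)COC2=O)[C@@H](OB(CCCC)CCCC)c4cc(Br)c(OCOC)cc4OCOC)cc(CC=C(C)C)c1OC | intermediate
15 | (2R,3R)-syn aldol imide | COCOc1cc([C@@H](C(=O)N2[C@H](Cc3ccccc3)COC2=O)[C@@H](O)c4cc(Br)c(OCOC)cc4OCOC)cc(CC=C(C)C)c1OC | intermediate
16 | (1R,2S)-2-ArB-1-[5-bromo-2,4-bis(methoxymethoxy)phenyl]propane-1,3-diol | COCOc1cc([C@@H](CO)[C@@H](O)c2cc(Br)c(OCOC)cc2OCOC)cc(CC=C(C)C)c1OC | intermediate
17 | C8≡C8a aryne of 16 (not isolated; drawn as the free diol, present as its dilithium alkoxide) | COCOc1cc([C@@H](CO)[C@@H](O)C2=C(OCOC)C=C(OCOC)C#C2)cc(CC=C(C)C)c1OC | intermediate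
18 | (3S,4R)-3-ArB-5,7-bis(methoxymethoxy)-3,4-dihydro-2H-chromen-4-ol | COCOc1cc([C@H]2COc3cc(OCOC)cc(OCOC)c3[C@@H]2O)cc(CC=C(C)C)c1OC | intermediate
19 | (3S)-3-ArB-5,7-bis(methoxymethoxy)-2,3-dihydro-4H-chromen-4-one | COCOc1cc([C@H]2COc3cc(OCOC)cc(OCOC)c3C2=O)cc(CC=C(C)C)c1OC | intermediate
20 | (3S)-5,7,3'-trihydroxy-4'-methoxy-5'-prenylisoflavanone | COc1c(O)cc([C@H]2COc3cc(O)cc(O)c3C2=O)cc1CC=C(C)C | target

**Totals**
Total steps: 12. Longest linear sequence: 11 (steps 1–6 and 8–12).

**Steps most likely to fail**

Step 10. Three processes may intervene.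
- Lithiation at C6 between the two acetal oxygens, followed by bromine migration.
- Capture of the aryne by the amine.
- A base-induced shift of the prenyl double bond.

The fallback replaces cine-substitution by ipso-substitution and needs no strong base. It sets out from 10 and comes back at 18. Vilsmeier–Haack formylation of commercial 5-bromoresorcinol should give 2-bromo-4,6-dihydroxybenzaldehyde F1, and NaH/MOMCl its bis(methoxymethyl) ether F2. The boron aldol of 10 with F2 under the conditions of step 8 would give the syn adduct F3, and LiBH4 the diol F4. An intramolecular Ullmann-type etherification (CuI, 1,10-phenanthroline, Cs2CO3, toluene, 110 °C) would then join O1 to the bromine-bearing C8a and deliver 18.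

Step 8. Addition to the electron-rich aldehyde may be slow. Retro-aldol cleavage on work-up, or epimerisation at the acidic carbon between imide and aryl group, may erode the stereocontrol.

The fallback replaces auxiliary control by catalyst control through dynamic kinetic resolution. It sets out from 7 and 12 and comes back at 19.
- The Ivanov reaction of the LDA-derived dianion of 7 with 12 would give the racemic hydroxy acid F5.
- LiAlH4 would give the racemic diol F6.
- The conditions of step 10 would give the racemic chromanol F7.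
- Dess–Martin oxidation would give the racemic ketone F8.
- Noyori–Ikariya transfer hydrogenation with RuCl(p-cymene)[(S,S)-TsDPEN] in HCO2H–Et3N, where the amine keeps C3 of F8 equilibrating, should reduce the (3S)-ketone selectively to the cis-(3S,4S)-chromanol F9.
- The conditions of step 11 would convert F9 into 19.

Step 12. Acid-catalysed enolisation of the C4 ketone during acetal cleavage may erode the configuration at C3, and solvent may add across the prenyl double bond.

The fallback replaces stereoretentive deprotection by separation with recycling. It sets out from 19 and comes back at 20. The acetals are cleaved without regard to configuration, and the enantiomers are separated by preparative chromatography on a polysaccharide chiral stationary phase. The (3R)-enantiomer F10 is re-equilibrated at C3 with a trace of Et3N in MeOH and fed back to the separation.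

**Further compounds**
F1 | step 10 | 2-bromo-4,6-dihydroxybenzaldehyde | O=Cc1c(O)cc(O)cc1Br
F2 | step 10 | 2-bromo-4,6-bis(methoxymethoxy)benzaldehyde | O=Cc1c(OCOC)cc(OCOC)cc1Br
F3 | step 10 | (4R)-4-benzyl-3-{(2R,3R)-2-ArB-3-[2-bromo-4,6-bis(methoxymethoxy)phenyl]-3-hydroxypropanoyl}-1,3-oxazolidin-2-one | COCOc1cc([C@@H](C(=O)N2[C@H](Cc3ccccc3)COC2=O)[C@@H](O)c4c(Br)cc(OCOC)cc4OCOC)cc(CC=C(C)C)c1OC
F4 | step 10 | (1R,2S)-2-ArB-1-[2-bromo-4,6-bis(methoxymethoxy)phenyl]propane-1,3-diol | COCOc1cc([C@@H](CO)[C@@H](O)c2c(Br)cc(OCOC)cc2OCOC)cc(CC=C(C)C)c1OC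
F5 | step 8 | racemic 2-ArB-3-[5-bromo-2,4-bis(methoxymethoxy)phenyl]-3-hydroxypropanoic acid | COCOc1cc(C(C(=O)O)C(O)c2cc(Br)c(OCOC)cc2OCOC)cc(CC=C(C)C)c1OC
F6 | step 8 | racemic 2-ArB-1-[5-bromo-2,4-bis(methoxymethoxy)phenyl]propane-1,3-diol | COCOc1cc(C(CO)C(O)c2cc(Br)c(OCOC)cc2OCOC)cc(CC=C(C)C)c1OC
F7 | step 8 | racemic 3-ArB-5,7-bis(methoxymethoxy)-3,4-dihydro-2H-chromen-4-ol | COCOc1cc(C2COc3cc(OCOC)cc(OCOC)c3C2O)cc(CC=C(C)C)c1OC
F8 | step 8 | racemic 3-ArB-5,7-bis(methoxymethoxy)-2,3-dihydro-4H-chromen-4-one | COCOc1cc(C2COc3cc(OCOC)cc(OCOC)c3C2=O)cc(CC=C(C)C)c1OC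
F9 | step 8 | (3S,4S)-3-ArB-5,7-bis(methoxymethoxy)-3,4-dihydro-2H-chromen-4-ol (cis) | COCOc1cc([C@H]2COc3cc(OCOC)cc(OCOC)c3[C@H]2O)cc(CC=C(C)C)c1OC
F10 | step 12 | (3R)-5,7,3'-trihydroxy-4'-methoxy-5'-prenylisoflavanone | COc1c(O)cc([C@@H]2COc3cc(O)cc(O)c3C2=O)cc1CC=C(C)C
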